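**Plan**
- Retrosynthesis: both ring–CH2 bonds (C3 of each quinone ring to C1 and C14 of the chain) are cut at once, giving two molecules of 2-hydroxy-5-methoxy-6-methyl-1,4-benzoquinone and tetradecanedial.
- Enabling feature: in each ring the chain-bearing C3 lies between C2–OH and C4=O, so it is the α-carbon of the vinylogous acid HO–C2=C3–C4=O and carries a CH2; the free hydroxyquinone is therefore a carbon nucleophile at exactly that atom.
- Forward, ring: the six-membered ring comes from 2-methylresorcinol and is raised in oxidation level by mono-O-methylation, para-oxidation to the quinone, Thiele–Winter acetoxylation and deacetylation/oxidation.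
- Forward, chain: tetradecane-1,14-diol is oxidised to the dialdehyde and joined to both finished rings in the last operation by a twofold amine-catalysed Knoevenagel condensation/Hantzsch ester reduction; no ring is formed there.
- Stereochemistry: the target has no stereocentre and no stereogenic double bond, so nothing has to be set.

Key step: step 6

Remark: in the last step the two chain ends react independently. Its three intermediates are written for the case in which one end is finished before the other begins, and the geometry of their exocyclic double bond is left open because that bond is reduced.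

**Route**

Step 1
Reactants: 1 2-methylresorcinol (2-methylbenzene-1,3-diol)
Product: 2 3-methoxy-2-methylphenol
Conditions: Me2SO4 (1.0 equiv), NaOH (1.0 equiv), H2O, 0 °C to rt; separation from diether and recovered diol
Reagents that add atoms: dimethyl sulfate, COS(=O)(=O)OC
Why: Williamson-type O-methylation of the monophenoxide with one equivalent of alkylating agent should give the monoether as the main component of a separable mixture, the two hydroxyl groups being equivalent.

Step 2
Reactants: 2 3-methoxy-2-methylphenol
Product: 3 2-methoxy-3-methyl-1,4-benzoquinone
Conditions: (KSO3)2NO (2.2 equiv), KH2PO4 buffer, H2O/acetone, 0 °C to rt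
Reagents that add atoms: potassium nitrosodisulfonate (Fremy's salt), [O]N(S(=O)(=O)[O-])S(=O)(=O)[O-].[K+].[K+]
Why: Teuber oxidation, in which one equivalent of the nitroxide abstracts the phenolic hydrogen and a second delivers oxygen to the unsubstituted carbon para to the hydroxyl group, should give the para-quinone.

Step 3
Reactants: 3 2-methoxy-3-methyl-1,4-benzoquinone
Product: 4 5-methoxy-6-methylbenzene-1,2,4-triyl triacetate
Conditions: Ac2O, H2SO4 (cat.), 0 °C to rt
Reagents that add atoms: acetic anhydride, CC(=O)OC(C)=O
Why: Thiele–Winter acetoxylation (acid-promoted conjugate addition of acetate, enolisation and peracetylation) should place the new oxygen at C5 of 3, para to the methoxy group, because the methoxy group turns C4=O into a vinylogous ester and leaves the C1=O enone, whose β-carbon is C5, as the electrophile.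

Step 4
Reactants: 4 5-methoxy-6-methylbenzene-1,2,4-triyl triacetate
Product: 6 2-hydroxy-5-methoxy-6-methyl-1,4-benzoquinone, via 5-methoxy-6-methylbenzene-1,2,4-triol 5 (not isolated)
Conditions: HCl (cat.), MeOH, reflux, Ar; evaporate; then FeCl3 (2.2 equiv), H2O/EtOAc, 0 °C
Reagents that add atoms: none
Why: Acid-catalysed transesterification should free the air-sensitive hydroxyhydroquinone, which iron trichloride oxidises by two electrons to the hydroxy-para-quinone; methanol is removed before the oxidation so that the vinylogous acid is not etherified.

Step 5
Reactants: 7 tetradecane-1,14-diol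
Product: 8 tetradecanedial
Conditions: TEMPO (10 mol %), PhI(OAc)2 (2.2 equiv), CH2Cl2, rt; used at once
Reagents that add atoms: none
Why: Oxoammonium-mediated (TEMPO/PhI(OAc)2) oxidation of primary alcohols should stop at the aldehyde in the absence of water, and the two termini are too far apart to interact.

Step 6
Reactants: 6 2-hydroxy-5-methoxy-6-methyl-1,4-benzoquinone (2.2 equiv); 8 tetradecanedial (1.0 equiv); 9 Hantzsch ester, diethyl 2,6-dimethyl-1,4-dihydropyridine-3,5-dicarboxylate (2.4 equiv)
Product: 13 3,3'-(tetradecane-1,14-diyl)bis(2-hydroxy-5-methoxy-6-methyl-1,4-benzoquinone) (CNP0278640.0), via alkylidene-trione aldehyde 10 (not isolated), via monoalkylated aldehyde 11 (not isolated), via alkylidene-trione quinone 12 (not isolated)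
Conditions: L-proline (40 mol % based on 8), CH2Cl2, rt, 8 added last; then air during work-up
Reagents that add atoms: none
Why: L-Proline condenses with each formyl group of 8 to an iminium ion that is attacked by C3 of 6, the α-carbon of the vinylogous acid HO–C2=C3–C4=O; loss of proline gives the 3-alkylidene-1,2,4-trione (an ortho-quinone methide, 10 and later 12), and 9 transfers hydride to its exocyclic carbon so that the hydroxyquinone is restored with a new ring–CH2 bond (11, then 13). The closest known reaction type is the amine-catalysed three-component reductive alkylation (Knoevenagel condensation/transfer hydrogenation) of 2-hydroxy-1,4-naphthoquinone and 2,5-dihydroxy-1,4-benzoquinone with aliphatic aldehydes and Hantzsch ester, run here at both ends of a dialdehyde. No ring is closed and no stereocentre is formed; both aldehyde carbons end as chain CH2 groups. The selectivity needed is chemoselectivity: hydride transfer to the alkylidene must outrun Michael addition of a second hydroxyquinone and aldol reaction of the aldehyde, which is served by having 9 in excess from the start and adding 8 last. Regiochemistry is fixed because C3 is the only unsubstituted ring carbon of 6, and the 5-methoxy group holds the ring in the para-quinone form so that no protecting group is needed; any hydroquinone formed by adventitious reduction should reoxidise in air.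

**Compound list**
1 | 2-methylresorcinol | Cc1c(O)cccc1O | starting material
2 | 3-methoxy-2-methylphenol | COc1cccc(O)c1C | intermediate
3 | 2-methoxy-3-methyl-1,4-benzoquinone | COC1=C(C)C(=O)C=CC1=O | intermediate
4 | 5-methoxy-6-methylbenzene-1,2,4-triyl triacetate | COc1c(C)c(OC(C)=O)c(OC(C)=O)cc1OC(C)=O | intermediate
5 | 5-methoxy-6-methylbenzene-1,2,4-triol | COc1c(C)c(O)c(O)cc1O | intermediate
6 | 2-hydroxy-5-methoxy-6-methyl-1,4-benzoquinone | COC1=C(C)C(=O)C(O)=CC1=O | intermediate
7 | tetradecane-1,14-diol | OCCCCCCCCCCCCCCO | starting material
8 | tetradecanedial | O=CCCCCCCCCCCCCC=O | intermediate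
9 | Hantzsch ester (diethyl 2,6-dimethyl-1,4-dihydropyridine-3,5-dicarboxylate) | CCOC(=O)C1=C(C)NC(C)=C(C1)C(=O)OCC | starting material
10 | 14-(3-methoxy-4-methyl-2,5,6-trioxocyclohex-3-en-1-ylidene)tetradecanal (either alkene geometry) | COC1=C(C)C(=O)C(=O)C(=CCCCCCCCCCCCCC=O)C1=O | intermediate
11 | 14-(2-hydroxy-5-methoxy-4-methyl-3,6-dioxocyclohexa-1,4-dien-1-yl)tetradecanal | COC1=C(C)C(=O)C(O)=C(CCCCCCCCCCCCCC=O)C1=O | intermediate
12 | 2-hydroxy-5-methoxy-6-methyl-3-[14-(3-methoxy-4-methyl-2,5,6-trioxocyclohex-3-en-1-ylidene)tetradecyl]-1,4-benzoquinone (either alkene geometry) | COC1=C(C)C(=O)C(O)=C(CCCCCCCCCCCCCC=C2C(=O)C(=O)C(C)=C(OC)C2=O)C1=O | intermediate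
13 | 3,3'-(tetradecane-1,14-diyl)bis(2-hydroxy-5-methoxy-6-methyl-1,4-benzoquinone), CNP0278640.0 | COC1=C(C)C(=O)C(O)=C(CCCCCCCCCCCCCCC2=C(O)C(=O)C(C)=C(OC)C2=O)C1=O | target

**Totals**
Total step count: 6. Longest linear sequence: 5 steps (steps 1, 2, 3, 4 and 6, from 1 to 13); the chain branch is step 5 followed by step 6.

**Steps most likely to fail**

Step 6. What may go wrong: the alkylidene intermediate may be captured by a second hydroxyquinone (Michael addition) before hydride transfer, the dialdehyde ends may undergo proline-mediated self-aldol reaction, or the catalyst may be consumed by conjugate substitution of the methoxy group, so that one chain end stays unreacted or oligomerises. Fallback, from 6 back to 13, by a radical instead of an ionic pathway to the same two ring–CH2 bonds: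
- Silver-catalysed oxidative decarboxylation of bought hexadecanedioic acid (OC(=O)CCCCCCCCCCCCCCC(=O)O, in excess) with AgNO3 (cat., monovalent silver) and (NH4)2S2O8 in MeCN/H2O at 65 °C in the presence of 6. The ω-carboxyalkyl radical should add to C3, the only free ring carbon, and reoxidation should give 15-(2-hydroxy-5-methoxy-4-methyl-3,6-dioxocyclohexa-1,4-dien-1-yl)pentadecanoic acid F1.
- A second decarboxylative coupling of F1 with an excess of 6 under the same conditions should give 13.

Step 3. What may go wrong: regiocontrol of the acetate addition may be lost, with attack at C6 (directed by the methyl group) competing with attack at C5, giving a mixture of triacetates that is hard to separate. Fallback, from 2 back to 4, in which the oxygen pattern is built on an ortho-quinone whose only free β-carbon is the desired one: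
- Magnesium-mediated ortho-formylation of 2 (MgCl2, Et3N, paraformaldehyde, MeCN, reflux) at its single free ortho position should give 2-hydroxy-4-methoxy-3-methylbenzaldehyde F2.
- Dakin oxidation (H2O2, NaOH) should give 4-methoxy-3-methylbenzene-1,2-diol F3.
- Oxidation with NaIO4 should give 4-methoxy-3-methyl-1,2-benzoquinone F4.
- Thiele–Winter acetoxylation of F4 (Ac2O, H2SO4 cat.) should add acetate at C5, the β-carbon of the carbonyl not conjugated to the methoxy group, and give 4.

Step 1. What may go wrong: the monoether may be methylated further at a rate similar to that of the diol, so that the desired product is only part of a statistical mixture. Fallback, from 1 back to 2: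
- Exhaustive methylation (excess Me2SO4, K2CO3, acetone, reflux) should give 2,6-dimethoxytoluene F5.
- Nucleophilic mono-demethylation with NaSEt in DMF at reflux should stop after one ether cleavage, because the phenoxide formed resists a second attack, and give 2 on acidification.

**Further compounds**
F1 | step 6 | 15-(2-hydroxy-5-methoxy-4-methyl-3,6-dioxocyclohexa-1,4-dien-1-yl)pentadecanoic acid | COC1=C(C)C(=O)C(O)=C(CCCCCCCCCCCCCCC(=O)O)C1=O
F2 | step 3 | 2-hydroxy-4-methoxy-3-methylbenzaldehyde | COc1ccc(C=O)c(O)c1C
F3 | step 3 | 4-methoxy-3-methylbenzene-1,2-diol | COc1ccc(O)c(O)c1C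
F4 | step 3 | 4-methoxy-3-methyl-1,2-benzoquinone | COC1=C(C)C(=O)C(=O)C=C1
F5 | step 1 | 2,6-dimethoxytoluene | COc1cccc(OC)c1C
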